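## Retrosynthetic overview
1. Retro-Diels–Alder opens the new cyclohexene ring (C12–Cq and C15–Ca bonds). This gives the labdane triene acid (7β-hydroxy-labda-8(17),12E,14-trien-18-oic acid) and a transient 2-chromonyl-5-methoxy-1,4-benzoquinone. The quinone is generated in situ by anodic oxidative demethylation of a 2',4',5'-trimethoxyflavone, so the key C–C bonds form inside the electrolysis.
2. The flavone comes from a Claisen–Schmidt chalcone (phloroacetophenone + 2,4,5-trimethoxybenzaldehyde) and I2/DMSO oxidative cyclisation.
3. The triene acid comes from Wittig methylenation of a 7β-hydroxy-8-ketone. The C7 hydroxyl comes from enolate hydroxylation. The 12E,14-diene comes from photo-deformylative desaturation of a keto-aldehyde. The keto-aldehyde comes from ozonolysis of the ring C alkene of pimaric acid.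
4. Ring order: the A/B trans-decalin is inherited from pimaric acid, and ring C is opened in steps 1–2. The chromone ring closes in step 6. The new cyclohexene ring forms in step 7, where the aromatic B ring is simultaneously unmasked as the quinone.

Assumptions (one line each):
- (+)-Pimaric acid is a cheap commercial chiral starting material. Its C13 configuration is irrelevant because C13 becomes sp².
- The diene must be 12E, with C11 and the C14 vinyl trans across C12=C13.
- The 12Z and 13(16)-ene diene by-products are removed by AgNO3-silica chromatography; the Z isomer is also a poor Diels–Alder diene.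
- The diastereomers from step 7 are separable by HPLC.

## Steps

**Step 1**
Reactants: **1** (+)-pimaric acid, pimara-8(14),15-dien-18-oic acid
Product: **2** 8-oxo keto-aldehyde (trans-decalone bearing the 4α-CO2H and a C9–CH2CH2–C(CH3)(CH=CH2)–CHO chain)
Conditions: O3 (1.0 equiv), CH2Cl2/MeOH 4:1, –78 °C; then Me2S, –78 °C → rt
Reagents that add atoms: ozone, O=[O+][O-] (supplies the two carbonyl O atoms)
Why: Ozonolysis (Criegee) cleaves the electron-rich trisubstituted ring alkene C8=C14 faster than the monosubstituted vinyl on the quaternary C13. No stereocentre is created, and the decalin centres are untouched.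

**Step 2**
Reactants: **2**
Product: **3** 17-nor-8-oxo-labda-12E,14-dien-18-oic acid
Conditions: Cu(OAc)2 (2.5 equiv), MeCN, hν (medium-pressure Hg lamp, Pyrex, λ > 290 nm), 20 °C, N2
Reagents that add atoms: none
Why: Norrish type I cleavage of the β,γ-unsaturated α-quaternary aldehyde (photodecarbonylation-type reactivity) gives a tertiary allylic radical and HCO•. Cu(II) oxidises HCO• to CO + H+ and oxidises the allylic radical (Kochi-type) to an allyl-Cu(III)/allyl cation. Loss of H+ from C12 then gives the thermodynamically favoured conjugated (E)-trisubstituted 12,14-diene. No stereocentre is set.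

**Step 3**
Reactants: **3**
Product: **4** 7β-hydroxy-8-oxo-17-norlabda-12E,14-dien-18-oic acid
Conditions: LDA (3.0 equiv), THF, –78 °C; then (±)-2-(phenylsulfonyl)-3-phenyloxaziridine, –78 °C; then K2CO3, MeOH, 25 °C; then 1 M HCl work-up
Reagents that add atoms: Davis oxaziridine, O=S(=O)(c1ccccc1)N1OC1c1ccccc1 (transfers one O)
Why: LDA first forms the carboxylate and then the kinetic enolate at the unhindered C7 (not the tertiary C9). Enolate hydroxylation (Davis) occurs from the axial α-face, anti to the 10β-methyl, to give the 7α-ketol. Mild base then epimerises it via the enol to the equatorial 7β-ketol, a thermodynamic outcome fixed by the trans-decalin.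

**Step 4**
Reactants: **4**
Product: **5** 7β-hydroxy-labda-8(17),12E,14-trien-18-oic acid
Conditions: Ph3P+CH3 Br– (6 equiv), KOtBu (5.5 equiv), THF, 0 → 65 °C; then 1 M HCl work-up
Reagents that add atoms: methyltriphenylphosphonium bromide, C[P+](c1ccccc1)(c1ccccc1)c1ccccc1.[Br-] (supplies the =CH2 carbon)
Why: Wittig methylenation builds the exocyclic C8=C17 alkene. Excess ylide covers the acid and alcohol, and the 7β stereocentre is not touched.

**Step 5**
Reactants: **6** 2,4,6-trihydroxyacetophenone; **7** 2,4,5-trimethoxybenzaldehyde
Product: **8** (E)-2',4',6'-trihydroxy-2,4,5-trimethoxychalcone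
Conditions: 50% aq. KOH, EtOH, rt, 48 h; then HCl
Reagents that add atoms: none
Why: Claisen–Schmidt aldol condensation; the E-enone is thermodynamically selected.

**Step 6**
Reactants: **8**
Product: **9** 5,7-dihydroxy-2',4',5'-trimethoxyflavone
Conditions: I2 (0.2 equiv), DMSO, 130 °C
Reagents that add atoms: none
Why: The 2'-OH adds in an oxa-Michael reaction to give the flavanone, and I2/DMSO then oxidises it to the flavone (oxidative cyclisation of a 2'-hydroxychalcone, as in chrysin syntheses). The para-related 2'/5'-OMe pair becomes the masked quinone and the 4'-OMe is retained.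

**Step 7**
Reactants: **9**; **5** (2.0 equiv)
Product: **10** dichrostachine E (target)
Conditions: divided cell (Nafion membrane), graphite-felt anode, Pt cathode, constant current (~2 mA/cm², 2.1 F/mol vs **9**), 0.2 M LiClO4, 2,6-di-tert-butyl-4-methylpyridine (2.5 equiv), anolyte MeCN/H2O 95:5 (catholyte same, with AcOH 5 equiv), 10 °C during electrolysis; then 40 °C, 24 h
Reagents that add atoms: water, O (supplies the two quinone C=O oxygens; the two OMe groups leave as MeOH)
Why: Proposed new method: anodic 2 e– oxidative demethylation of the 2',5'-dimethoxyarene (arene radical cation → water attack at the ipso carbon → loss of MeOH, twice) generates the transient 2-(5,7-dihydroxychromon-2-yl)-5-methoxy-1,4-benzoquinone, and the diene **5** traps it in situ in a Li+-promoted [4+2] cycloaddition. The quinone C2=C3 bond is the reactive dienophile, because the C1 carbonyl is deactivated by the vinylogous-ester OMe while the C4 carbonyl activates C2. The 2-methyl group and the C12 substituent of the diene both direct C12 to the chromonyl-bearing carbon, forming the vicinal quaternary/tertiary centres. Suprafacial addition gives the cis ring fusion (Ca–H cis to the chromonyl). The target's C11/chromonyl-cis relationship arises from the E-diene adding with the chromonyl group endo (quinone carbonyls exo), and that selectivity is not assured. Facial bias at C12, Ca and Cq comes only from the decalin, so a diastereomer mixture is expected and the target isomer is isolated by HPLC. Closest known reactions are anodic oxidation of 1,4-dimethoxyarenes to quinones and LiClO4- or Lewis-acid-promoted quinone Diels–Alder additions; the new element is running them as one electrochemical cascade on a 2-chromonylquinone with a hindered 1,2-disubstituted diene. This relies on assumed selectivity: with the hindered base the 5,7-phenols and the carboxylic acid stay protonated and oxidise at higher potential than the trialkoxyarene.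

## Compound list
1 | (+)-pimaric acid | C1=C2CC[C@@H]3[C@](C)(CCC[C@@]3(C)C(=O)O)[C@H]2CC[C@@]1(C)C=C | starting material
2 | 8-oxo-8,14-seco-pimarane keto-aldehyde | O=C1CC[C@@H]2[C@](C)(CCC[C@@]2(C)C(=O)O)[C@H]1CC[C@@](C)(C=C)C=O | intermediate
3 | 17-nor-8-oxo-labda-12E,14-dien-18-oic acid | O=C1CC[C@@H]2[C@](C)(CCC[C@@]2(C)C(=O)O)[C@H]1C/C=C(C)/C=C | intermediate
4 | 7β-hydroxy-8-oxo-17-norlabda-12E,14-dien-18-oic acid | O=C1[C@@H](O)C[C@@H]2[C@](C)(CCC[C@@]2(C)C(=O)O)[C@H]1C/C=C(C)/C=C | intermediate
5 | 7β-hydroxy-labda-8(17),12E,14-trien-18-oic acid | C=C1[C@@H](O)C[C@@H]2[C@](C)(CCC[C@@]2(C)C(=O)O)[C@H]1C/C=C(C)/C=C | intermediate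
6 | 2,4,6-trihydroxyacetophenone | CC(=O)c1c(O)cc(O)cc1O | starting material
7 | 2,4,5-trimethoxybenzaldehyde | O=Cc1cc(OC)c(OC)cc1OC | starting material
8 | (E)-2',4',6'-trihydroxy-2,4,5-trimethoxychalcone | COc1cc(OC)c(OC)cc1/C=C/C(=O)c1c(O)cc(O)cc1O | intermediate
9 | 5,7-dihydroxy-2',4',5'-trimethoxyflavone | COc1cc(OC)c(OC)cc1-c1cc(=O)c2c(O)cc(O)cc2o1 | intermediate
10 | dichrostachine E | C=C1[C@@H](O)C[C@@H]2[C@](C)(CCC[C@@]2(C)C(=O)O)[C@H]1C[C@@H]1C(C)=CC[C@H]2C(=O)C(OC)=CC(=O)[C@@]12c1cc(=O)c2c(O)cc(O)cc2o1 | target

**Total steps:** 7. **Longest linear sequence:** 5 (steps 1, 2, 3, 4, 7).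

## Three steps most likely to fail
1. **Step 7 (proposed new method).** Risks are competing anodic oxidation of the phenols or diene, quinone hydration or decomposition, a hindered cycloaddition, and low endo/exo and facial selectivity. Fallback (known chemistry): oxidise **9** to the quinone with CAN (2.2 equiv, MeCN/H2O, 0 °C). Then run a separate Diels–Alder with **5** under high pressure (12 kbar, CH2Cl2, 25 °C) or with Yb(OTf)3 catalysis, and separate the diastereomers by HPLC.
2. **Step 2.** The allylic radical may give the Δ13(16) isomer, acetate-trapped products or the 1,3-acyl-shift product. The C8 ketone may also absorb, and the diene may isomerise E/Z under ketone sensitisation. Fallback: Baeyer–Villiger oxidation of **2** (mCPBA, NaHCO3) to the tertiary allylic formate, then K2CO3/MeOH to the sclareol-type tertiary allylic alcohol. Dehydrate with Burgess reagent (acid transiently protected as its TMS ester with BSA), then separate the E isomer on AgNO3-silica.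
3. **Step 3.** The C7 hydroxylation may give a poor 7α/7β ratio or α-ketol isomerisation. Fallback: Wittig methylenation of **3** first, then SeO2/TBHP allylic oxidation at C7 and Dess–Martin oxidation to the 7-oxo-8(17)-ene enone. Luche reduction (NaBH4/CeCl3) would then favour the equatorial 7β-alcohol by axial hydride delivery.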